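**Plan**
1. Endgame cuts: the four aryl O–CH3 bonds and the pyrrole N–CH2 bond, giving bis(quinolinyl)pyrrole 24 and the side-chain chloride 35.
2. Pyrrole: with carboxyl groups restored at C2/C5, the ring is traced through a 1,2-diazine to diarylalkyne 17 and tetrazine 18; the alkyne carbons become pyrrole C3/C4.
3. Quinolines (key cut): in each benzo ring C4a–C5 and C8–C8a are cut. C5 (carbon), C6 (H), C7 (O) and C8 (O) are C2, C3, C4 and C5 of a 2-alkynyl-4-methoxyfuran whose ring oxygen becomes the 8-OH; C4a/C8a are C3/C2 of a pyridine, i.e. 2,3-pyridyne.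
4. Azecane: N–C10 (ring closure) and C3–C4 (chain assembly) are cut.
5. Forward: furan → blocked iodofuran → difurylalkyne → both benzo rings in one operation → diazine → pyrrole. Separately: chain coupling, then ten-membered ring closure. N-alkylation joins the halves and fourfold demethylation finishes.
6. Stereochemistry: the single stereocentre (azecane C3, S) is bought as (R)-3-bromo-2-methylpropan-1-ol; no later step makes or breaks a bond at it, and only the CIP descriptor changes.

Key step: step 5

Assumption: the target is the neutral free base, S at azecane C3 as drawn; it is an air-sensitive bis-catechol to be handled under argon, and compounds 1, 8, 13, 18, 25, 26, 29 and 34 are taken as purchasable.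

**Route**

Step 1
Reactants: 1 methyl tetronate (4-methoxyfuran-2(5H)-one)
Product: 3 3-methoxyfuran, via lactol 2 (not isolated)
Conditions: i-Bu2AlH (1.1 equiv), CH2Cl2, −78 °C; aq. potassium sodium tartrate; TsOH (cat.), Et2O, rt; distil
Reagents that add atoms: none
Why: At −78 °C i-Bu2AlH adds once to the lactone carbonyl and the aluminium hemiacetal survives until work-up, after which acid-catalysed loss of water from lactol 2 is driven by aromatisation (reduction–dehydration of a butenolide to a furan).

Step 2
Reactants: 3 3-methoxyfuran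
Product: 7 5-iodo-3-methoxy-2-(trimethylsilyl)furan, via 2-lithio-3-methoxyfuran 4 (not isolated), via 3-methoxy-2-(trimethylsilyl)furan 5 (not isolated), via 5-lithio-3-methoxy-2-(trimethylsilyl)furan 6 (not isolated)
Conditions: n-BuLi (1.05 equiv), THF, −78 → 0 °C; Me3SiCl (1.0 equiv), −78 °C → rt; n-BuLi (1.1 equiv), −78 → −20 °C; I2, −78 °C
Reagents that add atoms: chlorotrimethylsilane, C[Si](C)(C)Cl; iodine, II
Why: Alpha-lithiation of the furan occurs first at C2, which lies between the ring oxygen and the methoxy group, so silylation blocks this site and the second n-BuLi can only deprotonate the remaining alpha position C5 before the iodine quench (sequential directed metalation with a removable silyl blocking group).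

Step 3
Reactants: 7 5-iodo-3-methoxy-2-(trimethylsilyl)furan (2 equiv); 8 ethynyltrimethylsilane (1 equiv)
Product: 11 1,2-bis(4-methoxy-5-(trimethylsilyl)furan-2-yl)ethyne, via silylalkyne 9 (not isolated), via terminal alkyne 10 (not isolated)
Conditions: PdCl2(PPh3)2 (6 mol%), CuI (copper iodide, 10 mol%), DBU (6 equiv), H2O (0.4 equiv per 7), MeCN, rt → 60 °C
Reagents that add atoms: none
Why: One-pot twofold Sonogashira coupling, in which the iodofuran couples with 8, DBU/water cleaves the alkynyl C–Si bond of 9 selectively (the furyl C–Si bonds are inert to amidine base) and the liberated alkyne 10 couples with the second equivalent of 7.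

Step 4
Reactants: 11 1,2-bis(4-methoxy-5-(trimethylsilyl)furan-2-yl)ethyne
Product: 12 1,2-bis(4-methoxyfuran-2-yl)ethyne
Conditions: n-Bu4NF (2.5 equiv), wet THF, 0 °C → rt
Reagents that add atoms: none
Why: Fluoride-mediated protodesilylation of the 2-silylfurans, in which the pentacoordinate silicate releases a furyl anion equivalent stabilised by the adjacent ring oxygen and methoxy group, removes both blocking groups under non-acidic conditions that the electron-rich furans tolerate.

Step 5
Reactants: 12 1,2-bis(4-methoxyfuran-2-yl)ethyne; 13 3-(trimethylsilyl)pyridin-2-yl trifluoromethanesulfonate (4 equiv)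
Product: 16 5,5'-(ethyne-1,2-diyl)bis(7-methoxyquinolin-8-ol), via 2,3-pyridyne 14 (not isolated), via bis-epoxy cycloadduct 15 (not isolated)
Conditions: CsF (8 equiv), MeCN, rt, 13 added over 6 h; filter, concentrate; CF3CO2H, CH2Cl2, 0 °C → rt; NaHCO3 work-up
Reagents that add atoms: none
Why: Fluoride attacks silicon of 13 and triflate departs to give 2,3-pyridyne 14, which adds across C2 and C5 of each furan in a concerted, asynchronous [4+2] cycloaddition (the aryne–furan Diels–Alder reaction, known for 2,3-pyridyne with simple furans), and CF3CO2H then isomerises the 5,8-epoxy-5,8-dihydroquinolines of 15 to quinolin-8-ols (the standard acid opening of 1,4-epoxy-1,4-dihydroarenes to phenols). Each benzo ring closes by intermolecular [4+2] ring formation that makes C4a–C5 and C8–C8a, and the oxygen bridge becomes the C8 hydroxyl. The four bridgehead stereocentres of 15 form without control as a diastereomer mixture, which does not matter because aromatisation deletes them. The step needs regioselectivity: the unsubstituted furan carbon next to the methoxy-bearing carbon is the nucleophilic end of the diene and should lead bond formation to C2 of the pyridyne, the electrophilic aryne carbon beside nitrogen, while the alkynyl-substituted furan carbon closes onto C3. Ring opening has one outcome only, since C5 is quaternary and its C–O bond ionises to a propargylic cation that the C6=C7 enol ether turns into an oxocarbenium ion, after which loss of H8 aromatises the ring. Chemoselectivity for the furans over the central alkyne rests on the much higher rate of aryne capture by furan dienes, and slow addition of 13 keeps the pyridyne concentration low so that capture by the second furan is favoured over self-reaction.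

Step 6
Reactants: 16 5,5'-(ethyne-1,2-diyl)bis(7-methoxyquinolin-8-ol)
Product: 17 1,2-bis(7,8-dimethoxyquinolin-5-yl)ethyne
Conditions: MeI (2.5 equiv), K2CO3, DMF, rt
Reagents that add atoms: iodomethane, CI
Why: Williamson O-methylation of the two phenoxides, which as in the standard preparation of 8-methoxyquinoline outruns quaternisation of the ring nitrogen because the peri oxygen shields it.

Step 7
Reactants: 17 1,2-bis(7,8-dimethoxyquinolin-5-yl)ethyne; 18 dimethyl 1,2,4,5-tetrazine-3,6-dicarboxylate (2.5 equiv)
Product: 20 dimethyl 4,5-bis(7,8-dimethoxyquinolin-5-yl)pyridazine-3,6-dicarboxylate, via tetraazabicyclooctatriene adduct 19 (not isolated)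
Conditions: mesitylene, 140 °C, sealed tube
Reagents that add atoms: none
Why: Inverse-electron-demand Diels–Alder reaction of the electron-poor tetrazine with the alkyne, each alkyne carbon being conjugated para to an 8-methoxy group, followed by retro-[4+2] loss of N2 from 19 (Carboni–Lindsey reaction as used in the Boger diazine synthesis).

Step 8
Reactants: 20 dimethyl 4,5-bis(7,8-dimethoxyquinolin-5-yl)pyridazine-3,6-dicarboxylate
Product: 22 dimethyl 3,4-bis(7,8-dimethoxyquinolin-5-yl)-1H-pyrrole-2,5-dicarboxylate, via 1,4-dihydropyridazine 21 (not isolated)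
Conditions: Zn dust (excess), AcOH, rt
Reagents that add atoms: none
Why: Boger reductive ring contraction, in which Zn in AcOH reduces the ester-activated diazine to the 1,4-dihydro compound 21, cleaves its N–N bond and the resulting amino-imine recloses with loss of NH3 to the pyrrole, while quinolines and aryl ethers are inert to Zn/AcOH at rt.

Step 9
Reactants: 22 dimethyl 3,4-bis(7,8-dimethoxyquinolin-5-yl)-1H-pyrrole-2,5-dicarboxylate
Product: 24 5,5'-(1H-pyrrole-3,4-diyl)bis(7,8-dimethoxyquinoline), via dipotassium dicarboxylate 23 (not isolated)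
Conditions: KOH, HOCH2CH2OH, 170 °C, under Ar
Reagents that add atoms: none
Why: Saponification followed by thermal protodecarboxylation of the pyrrole-2,5-dicarboxylate through ipso C-protonation is the classical way to alpha-free pyrroles from their esters, and any stray ether cleavage would be harmless because all four ethers are removed in step 17.

Step 10
Reactants: 25 (R)-3-bromo-2-methylpropan-1-ol; 26 tert-butyl(6-bromohexyloxy)dimethylsilane
Product: 28 (S)-9-((tert-butyldimethylsilyl)oxy)-2-methylnonan-1-ol, via Grignard reagent 27 (not isolated)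
Conditions: 26, Mg, THF, 40 °C; 25, MeMgCl (1.0 equiv), THF, −40 °C; then 27 (1.5 equiv), Li2CuCl4 (5 mol%), −40 °C → rt
Reagents that add atoms: none
Why: Kochi-type sp3–sp3 cross-coupling of the primary bromide (as its magnesium alkoxide) with Grignard reagent 27 under Li2CuCl4 catalysis; bond formation occurs at CH2Br, so the neighbouring stereocentre is carried over unchanged and only its descriptor changes from R to S.

Step 11
Reactants: 28 (S)-9-((tert-butyldimethylsilyl)oxy)-2-methylnonan-1-ol; 29 tert-butyl ((2-nitrophenyl)sulfonyl)carbamate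
Product: 30 tert-butyl (S)-(9-((tert-butyldimethylsilyl)oxy)-2-methylnonyl)((2-nitrophenyl)sulfonyl)carbamate
Conditions: PPh3, DIAD, THF, 0 °C → rt
Reagents that add atoms: none
Why: Fukuyama–Mitsunobu reaction, in which the acidic N–H of 29 is alkylated by the PPh3/DIAD-activated primary alcohol in an SN2 displacement at CH2 that does not involve the adjacent stereocentre.

Step 12
Reactants: 30 tert-butyl (S)-(9-((tert-butyldimethylsilyl)oxy)-2-methylnonyl)((2-nitrophenyl)sulfonyl)carbamate
Product: 31 (S)-N-(9-hydroxy-2-methylnonyl)-2-nitrobenzenesulfonamide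
Conditions: HCl (3 M, from AcCl) in MeOH, 0 °C → rt
Reagents that add atoms: none
Why: Methanolic HCl solvolyses the primary silyl ether and removes the Boc group by tert-butyl cation loss and decarboxylation in one operation, the nosylamide being stable to acid.

Step 13
Reactants: 31 (S)-N-(9-hydroxy-2-methylnonyl)-2-nitrobenzenesulfonamide
Product: 32 (S)-3-methyl-1-((2-nitrophenyl)sulfonyl)azecane
Conditions: PPh3 (3 equiv), DIAD (3 equiv), toluene–THF, 0.005 M, slow addition of 31, rt
Reagents that add atoms: none
Why: Intramolecular Fukuyama–Mitsunobu N-alkylation under high dilution (10-exo-tet), a closure established for eight- to ten-membered cyclic amines because the acidic nosylamide is alkylated quickly at the unhindered terminal carbon; the stereocentre is not involved.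

Step 14
Reactants: 32 (S)-3-methyl-1-((2-nitrophenyl)sulfonyl)azecane
Product: 33 (S)-3-methylazecane
Conditions: PhSH, K2CO3, MeCN, 40 °C; acid–base extraction
Reagents that add atoms: none
Why: Fukuyama nosyl cleavage, in which thiolate adds ipso to the nitroarene to give a Meisenheimer complex that collapses with loss of SO2 and the free secondary amine.

Step 15
Reactants: 33 (S)-3-methylazecane; 34 1-bromo-3-chloropropane (3 equiv)
Product: 35 (S)-1-(3-chloropropyl)-3-methylazecane
Conditions: K2CO3, MeCN, rt; used promptly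
Reagents that add atoms: none
Why: SN2 N-alkylation at the C–Br end of the dihalide, bromide being the far better leaving group, with excess dihalide suppressing double amination.

Step 16
Reactants: 24 5,5'-(1H-pyrrole-3,4-diyl)bis(7,8-dimethoxyquinoline); 35 (S)-1-(3-chloropropyl)-3-methylazecane
Product: 36 5,5'-(1-(3-((S)-3-methylazecan-1-yl)propyl)-1H-pyrrole-3,4-diyl)bis(7,8-dimethoxyquinoline)
Conditions: NaH, DMF, 0 °C; 35, NaI (cat.), 60 °C
Reagents that add atoms: none
Why: N-Alkylation of the sodium pyrrolide in DMF, where the dissociated anion reacts at nitrogen with the primary chloride (directly or through the azetidinium ion derived from 35, which opens to the same product).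

Step 17
Reactants: 36 5,5'-(1-(3-((S)-3-methylazecan-1-yl)propyl)-1H-pyrrole-3,4-diyl)bis(7,8-dimethoxyquinoline)
Product: 37 5,5'-(1-(3-((S)-3-methylazecan-1-yl)propyl)-1H-pyrrole-3,4-diyl)bis(quinoline-7,8-diol)
Conditions: BBr3 (12 equiv), CH2Cl2, −78 °C → rt; MeOH, then aq. NaHCO3 under Ar
Reagents that add atoms: none
Why: BBr3 first saturates the four basic nitrogens and then coordinates each ether oxygen, bromide removes the methyl groups by SN2 and methanolysis of the borates frees both catechols (Lewis acid ether cleavage as used for polymethoxylated 3,4-diarylpyrroles); the remote sp3 stereocentre is unaffected.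

**Compound list**

1 | methyl tetronate (4-methoxyfuran-2(5H)-one) | COC1=CC(=O)OC1 | starting material
2 | 4-methoxy-2,5-dihydrofuran-2-ol (lactol, racemic, not isolated) | COC1=CC(O)OC1 | intermediate
3 | 3-methoxyfuran | COc1ccoc1 | intermediate
4 | 2-lithio-3-methoxyfuran (not isolated) | COc1ccoc1[Li] | intermediate
5 | 3-methoxy-2-(trimethylsilyl)furan (not isolated) | COc1ccoc1[Si](C)(C)C | intermediate
6 | 5-lithio-3-methoxy-2-(trimethylsilyl)furan (not isolated) | COc1cc([Li])oc1[Si](C)(C)C | intermediate
7 | 5-iodo-3-methoxy-2-(trimethylsilyl)furan | COc1cc(I)oc1[Si](C)(C)C | intermediate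
8 | ethynyltrimethylsilane | C#C[Si](C)(C)C | starting material
9 | 3-methoxy-2-(trimethylsilyl)-5-((trimethylsilyl)ethynyl)furan (silylalkyne, not isolated) | COc1cc(C#C[Si](C)(C)C)oc1[Si](C)(C)C | intermediate
10 | 5-ethynyl-3-methoxy-2-(trimethylsilyl)furan (terminal alkyne, not isolated) | COc1cc(C#C)oc1[Si](C)(C)C | intermediate
11 | 1,2-bis(4-methoxy-5-(trimethylsilyl)furan-2-yl)ethyne | COc1cc(C#Cc2cc(OC)c([Si](C)(C)C)o2)oc1[Si](C)(C)C | intermediate
12 | 1,2-bis(4-methoxyfuran-2-yl)ethyne | COc1coc(C#Cc2cc(OC)co2)c1 | intermediate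
13 | 3-(trimethylsilyl)pyridin-2-yl trifluoromethanesulfonate | C[Si](C)(C)c1cccnc1OS(=O)(=O)C(F)(F)F | starting material
14 | 2,3-pyridyne (2,3-didehydropyridine, not isolated) | C1=CC#CN=C1 | intermediate
15 | 5,5'-(ethyne-1,2-diyl)bis(7-methoxy-5,8-dihydro-5,8-epoxyquinoline) (bis-epoxy cycloadduct, diastereomer mixture, not isolated) | COC1=CC2(C#CC34C=C(OC)C(O3)c3ncccc34)OC1c1ncccc12 | intermediate
16 | 5,5'-(ethyne-1,2-diyl)bis(7-methoxyquinolin-8-ol) | COc1cc(C#Cc2cc(OC)c(O)c3ncccc23)c2cccnc2c1O | intermediate
17 | 1,2-bis(7,8-dimethoxyquinolin-5-yl)ethyne | COc1cc(C#Cc2cc(OC)c(OC)c3ncccc23)c2cccnc2c1OC | intermediate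
18 | dimethyl 1,2,4,5-tetrazine-3,6-dicarboxylate | COC(=O)c1nnc(C(=O)OC)nn1 | starting material
19 | dimethyl 7,8-bis(7,8-dimethoxyquinolin-5-yl)-2,3,5,6-tetraazabicyclo[2.2.2]octa-2,5,7-triene-1,4-dicarboxylate (not isolated) | COC(=O)C12N=NC(C(=O)OC)(N=N1)C(c1cc(OC)c(OC)c3ncccc13)=C2c1cc(OC)c(OC)c2ncccc12 | intermediate
20 | dimethyl 4,5-bis(7,8-dimethoxyquinolin-5-yl)pyridazine-3,6-dicarboxylate | COC(=O)c1nnc(C(=O)OC)c(-c2cc(OC)c(OC)c3ncccc23)c1-c1cc(OC)c(OC)c2ncccc12 | intermediate
21 | dimethyl 4,5-bis(7,8-dimethoxyquinolin-5-yl)-1,4-dihydropyridazine-3,6-dicarboxylate (racemic, not isolated) | COC(=O)C1=NNC(C(=O)OC)=C(c2cc(OC)c(OC)c3ncccc23)C1c1cc(OC)c(OC)c2ncccc12 | intermediate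
22 | dimethyl 3,4-bis(7,8-dimethoxyquinolin-5-yl)-1H-pyrrole-2,5-dicarboxylate | COC(=O)c1[nH]c(C(=O)OC)c(-c2cc(OC)c(OC)c3ncccc23)c1-c1cc(OC)c(OC)c2ncccc12 | intermediate
23 | dipotassium 3,4-bis(7,8-dimethoxyquinolin-5-yl)-1H-pyrrole-2,5-dicarboxylate (not isolated) | [K+].[K+].[O-]C(=O)c1[nH]c(C([O-])=O)c(-c2cc(OC)c(OC)c3ncccc23)c1-c1cc(OC)c(OC)c2ncccc12 | intermediate
24 | 5,5'-(1H-pyrrole-3,4-diyl)bis(7,8-dimethoxyquinoline) | COc1cc(-c2c[nH]cc2-c2cc(OC)c(OC)c3ncccc23)c2cccnc2c1OC | intermediate
25 | (R)-3-bromo-2-methylpropan-1-ol | C[C@H](CO)CBr | starting material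
26 | tert-butyl(6-bromohexyloxy)dimethylsilane | CC(C)(C)[Si](C)(C)OCCCCCCBr | starting material
27 | (6-((tert-butyldimethylsilyl)oxy)hexyl)magnesium bromide (Grignard reagent, not isolated) | CC(C)(C)[Si](C)(C)OCCCCCC[Mg]Br | intermediate
28 | (S)-9-((tert-butyldimethylsilyl)oxy)-2-methylnonan-1-ol | C[C@H](CO)CCCCCCCO[Si](C)(C)C(C)(C)C | intermediate
29 | tert-butyl ((2-nitrophenyl)sulfonyl)carbamate | CC(C)(C)OC(=O)NS(=O)(=O)c1ccccc1[N+](=O)[O-] | starting material
30 | tert-butyl (S)-(9-((tert-butyldimethylsilyl)oxy)-2-methylnonyl)((2-nitrophenyl)sulfonyl)carbamate | C[C@H](CN(C(=O)OC(C)(C)C)S(=O)(=O)c1ccccc1[N+](=O)[O-])CCCCCCCO[Si](C)(C)C(C)(C)C | intermediate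
31 | (S)-N-(9-hydroxy-2-methylnonyl)-2-nitrobenzenesulfonamide | C[C@H](CNS(=O)(=O)c1ccccc1[N+](=O)[O-])CCCCCCCO | intermediate
32 | (S)-3-methyl-1-((2-nitrophenyl)sulfonyl)azecane | C[C@H]1CCCCCCCN(S(=O)(=O)c2ccccc2[N+](=O)[O-])C1 | intermediate
33 | (S)-3-methylazecane | C[C@H]1CCCCCCCNC1 | intermediate
34 | 1-bromo-3-chloropropane | ClCCCBr | starting material
35 | (S)-1-(3-chloropropyl)-3-methylazecane | C[C@H]1CCCCCCCN(CCCCl)C1 | intermediate
36 | 5,5'-(1-(3-((S)-3-methylazecan-1-yl)propyl)-1H-pyrrole-3,4-diyl)bis(7,8-dimethoxyquinoline) | C[C@H]1CCCCCCCN(CCCn2cc(-c3cc(OC)c(OC)c4ncccc34)c(-c3cc(OC)c(OC)c4ncccc34)c2)C1 | intermediate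
37 | 5,5'-(1-(3-((S)-3-methylazecan-1-yl)propyl)-1H-pyrrole-3,4-diyl)bis(quinoline-7,8-diol) (halitulin) | C[C@H]1CCCCCCCN(CCCn2cc(-c3cc(O)c(O)c4ncccc34)c(-c3cc(O)c(O)c4ncccc34)c2)C1 | target

**Count and risks**

Total steps: 17. Longest linear sequence: 11 steps (steps 1–9, 16 and 17, from methyl tetronate); the side chain is a six-step branch (steps 10–15) that joins at step 16.

Steps most likely to fail:

Step 5. The two cycloadditions may take mixed orientations, giving isomeric bis-quinolinols. Pyridyne may also be consumed by self-reaction, or by the pyridine nitrogens and enol ether of the first adduct, before the second furan has reacted. The fallback sets out from ethynyltrimethylsilane 8 and comes back at 17. Purchased 2,3-dimethoxyaniline F1 would be converted by a Skraup reaction (glycerol, H2SO4, sodium 3-nitrobenzenesulfonate, 140 °C) into 7,8-dimethoxyquinoline F2. Bromination of F2 with N-bromosuccinimide in MeCN should occur para to the 8-methoxy group to give 5-bromo-7,8-dimethoxyquinoline F3. The one-pot twofold Sonogashira coupling of F3 with 8 under the conditions of step 3 (at 80 °C) would then give 17 directly, replacing steps 1–6.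

Step 13. Intermolecular Mitsunobu coupling to dimers and oligomers may outrun closure of the strained ten-membered ring. The fallback sets out from 29 and comes back at 32, closing the ring by C=C formation instead of C–N formation. (S)-2-Methylpent-4-en-1-ol F4 (purchased, or made by Evans allylation and reduction) would be coupled with 29 under Mitsunobu conditions to give tert-butyl (S)-(2-methylpent-4-en-1-yl)((2-nitrophenyl)sulfonyl)carbamate F5. CF3CO2H would remove the Boc group to give (S)-N-(2-methylpent-4-en-1-yl)-2-nitrobenzenesulfonamide F6. Alkylation with 6-bromohex-1-ene (K2CO3, DMF) would give the diene (S)-N-(hex-5-en-1-yl)-N-(2-methylpent-4-en-1-yl)-2-nitrobenzenesulfonamide F7. Ring-closing metathesis with the second-generation Grubbs catalyst RuCl2(=CHPh)(H2IMes)(PCy3) in dilute refluxing CH2Cl2 would give (S)-3-methyl-1-((2-nitrophenyl)sulfonyl)-1,2,3,4,7,8,9,10-octahydroazecine F8 as an E/Z mixture. Diimide (TsNHNH2, NaOAc, aqueous THF, reflux) would saturate the alkene without touching the nitro group and give 32.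

Step 7. The hindered bis(quinolin-5-yl)alkyne may cycloadd more slowly than the tetrazine decomposes at the temperature required. The fallback sets out from 17 and comes back at 23. Oxidation of the alkyne (PdCl2 cat., DMSO, 140 °C) would give 1,2-bis(7,8-dimethoxyquinolin-5-yl)ethane-1,2-dione F9. Hinsberg condensation with purchased dimethyl 2,2'-(acetylazanediyl)diacetate F10 (NaOMe, MeOH, reflux, then aq. NaOH) would give 3,4-bis(7,8-dimethoxyquinolin-5-yl)-1H-pyrrole-2,5-dicarboxylic acid F11. Dissolved in KOH/ethylene glycol, F11 is the salt 23 and would be carried through step 9 to 24.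

**Further compounds**

F1 | step 5 | 2,3-dimethoxyaniline | COc1cccc(N)c1OC
F2 | step 5 | 7,8-dimethoxyquinoline | COc1ccc2cccnc2c1OC
F3 | step 5 | 5-bromo-7,8-dimethoxyquinoline | COc1cc(Br)c2cccnc2c1OC
F4 | step 13 | (S)-2-methylpent-4-en-1-ol | C[C@H](CO)CC=C
F5 | step 13 | tert-butyl (S)-(2-methylpent-4-en-1-yl)((2-nitrophenyl)sulfonyl)carbamate | C[C@H](CN(C(=O)OC(C)(C)C)S(=O)(=O)c1ccccc1[N+](=O)[O-])CC=C
F6 | step 13 | (S)-N-(2-methylpent-4-en-1-yl)-2-nitrobenzenesulfonamide | C[C@H](CNS(=O)(=O)c1ccccc1[N+](=O)[O-])CC=C
F7 | step 13 | (S)-N-(hex-5-en-1-yl)-N-(2-methylpent-4-en-1-yl)-2-nitrobenzenesulfonamide | C[C@H](CN(CCCCC=C)S(=O)(=O)c1ccccc1[N+](=O)[O-])CC=C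
F8 | step 13 | (S)-3-methyl-1-((2-nitrophenyl)sulfonyl)-1,2,3,4,7,8,9,10-octahydroazecine (E/Z mixture) | C[C@H]1CC=CCCCCN(S(=O)(=O)c2ccccc2[N+](=O)[O-])C1
F9 | step 7 | 1,2-bis(7,8-dimethoxyquinolin-5-yl)ethane-1,2-dione | COc1cc(C(=O)C(=O)c2cc(OC)c(OC)c3ncccc23)c2cccnc2c1OC
F10 | step 7 | dimethyl 2,2'-(acetylazanediyl)diacetate | COC(=O)CN(C(C)=O)CC(=O)OC
F11 | step 7 | 3,4-bis(7,8-dimethoxyquinolin-5-yl)-1H-pyrrole-2,5-dicarboxylic acid | OC(=O)c1[nH]c(C(O)=O)c(-c2cc(OC)c(OC)c3ncccc23)c1-c1cc(OC)c(OC)c2ncccc12
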